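## Structural features

The target is a 2H-chromene: a benzene ring (C4a–C8a) with a free hydroxyl at C6 and a methyl at C8, fused to a pyran ring O1–C2–C3=C4 whose cis C3=C4 bond is conjugated with the arene. C2 is the only stereocentre, (S), a fully substituted tertiary-ether carbon bonded to O1, CH3, ring carbon C3 and chain carbon C1'; no neighbouring stereocentre exists from which it could be relayed. The chain C1'–C12' holds three isolated trisubstituted olefins: C3'=C4' (E, methyl branch), C7'=C8' (2Z, carboxyl on C8' cis to C6', the less stable geometry) and the terminal prenyl C11'=C12'. Fragile elements are the electron-rich 6-hydroxychromene (air oxidation in base), the C2–O1 bond (acid ionisation or photochemical/thermal ring opening gives a planar ortho-quinone methide and racemises C2), the Z-enoate (isomerisation) and the skipped polyene (acid-induced cyclisation, unselective reduction). The real difficulty is C2: the usual chromene-forming reactions pass through that same planar ortho-quinone methide and give racemate. The feature exploited here is that C2 carries two two-carbon arms of like origin, C3=C4 in the ring and C1'–C2' in the chain. If C3=C4 is cut, both arms are vinyl groups, C2 becomes a non-stereogenic divinyl carbinol ether carbon, and closing the ring is the act that creates the stereocentre. The Z geometry at C7'=C8' is independent of the ring and can be solved in an achiral chain fragment.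

## Logic of the disconnections

22 ⇒ 20. The phenol O–H and acid O–H are returned to O–Si and O–CH3 bonds. The free 6-hydroxychromene is the most oxidation-prone form and the acid would interfere with the organometallic steps. There is no skeletal gain, but all C–C chemistry can be run on protected material. The unmasking (through 21) must not isomerise the Z-enoate or open the pyran ring.

20 ⇒ 10 + 18. The C2'–C3' single bond between the sp3 chain carbon and the alkenyl carbon is cut. This separates the stereogenic bicyclic part from an achiral chain that holds both geometrically defined olefins, and the ring fragment then needs only a vinyl group at C2. The gain is convergence into two fragments of similar size. The forward coupling (through 19) must hydroborate only the terminal vinyl of 10 and transfer the alkyl group with retention of the alkenyl geometry of 18, leaving enoate, ring olefin and silyl ether alone.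

10 ⇒ 9 (key). The C3=C4 double bond of the pyran ring is cut. After this cut C3 and C1' are both termini of vinyl groups on C2, so C2 of 9 is not a stereocentre and 9 is achiral. Ring and stereocentre disappear together, and the vinyl group that the ring closure does not use is exactly the handle needed for the chain. The forward step must choose one of two enantiotopic vinyl groups under catalyst control and must not be reversed afterwards.

9 ⇒ 7 (through 8) ⇒ 6. Both terminal C=CH2 bonds on the C2 arms are cut (carbonyl olefination) and the oxidation level is taken back to two ester groups. Two identical arms can be processed at the same time, and the skeleton reduces to a 2-aryloxy-2-methylmalonate. The electrophilic 1,3-dialdehyde 8 must be olefinated twice before it hydrates or fragments.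

6 ⇒ 4 + 5. The aryl O–C(tertiary) bond (the later O1–C2) is cut. A tertiary ether carbon with two identical arms is available as 5, whose ester groups activate the tertiary carbon for substitution. The gain is a phenol and a commercial C4 unit. The forward step is O-alkylation of a 2,6-disubstituted phenoxide at a tertiary centre.

4 ⇒ 3 ⇒ 2 ⇒ 1. The cuts are the C4=CH2 bond (methylenation), the C4a–CHO bond (ortho-formylation) and the O–Si bond. The oxygenation pattern of the arene, with the later O1 flanked by the methyl group and the second oxygen para to it, is that of 1. The forward steps need silylation of the less hindered hydroxyl and formylation ortho to the free one.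

18 ⇒ 17 + 13. The C7'=C8' double bond is cut (carbonyl olefination). This joins a small aldehyde to a phosphonate that already carries the homoprenyl branch and the ester. The forward step must deliver the Z geometry under kinetic control.

13 ⇒ 11 + 12 and 17 ⇒ 16 ⇒ 14 (through 15). The C8'–C9' bond is cut (enolate alkylation); the C4'–CH3 and C3'–I bonds are cut (syn carbometallation of an alkyne, then iodinolysis) and the oxidation level is adjusted. All starting materials are commercial. The carbometallation must fix the E geometry of C3'=C4'.

## Other disconnections considered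

Alternative 1: (first to come to mind) Cut O1–C2 and C4–C4a and condense a methylhydroquinone derivative with the polyenal A1. The forward key step is condensation to an ortho-quinone methide and oxa-6π electrocyclisation to the chromene A2. The ring closure starts from a planar, achiral intermediate, so A2 would be racemic and a single enantiomer would need a late resolution. A1 is also a long linear polyene that must be finished before the ring exists, and the condensation has to choose between several free ortho positions.

Alternative 2: Cut C2–C1' and form it by dearomatisation. Chromone A3 would be converted into its flat 4-silyloxybenzopyrylium ion and a copper acetylide added to C2 under chiral bis(oxazoline) control to give the 2-alkynylchromanone A4. This joins a chain carbon and sets C2 in one step, but the nucleophile has to be an alkyne. The alkyne must then be reduced and the C4 carbonyl reduced and eliminated, three redox corrections after the stereocentre is made. The 2-methyl group of the cation is also acidic (competing deprotonation to a 2-methylene chromene), and A3 needs a regioselective acylation of the hydroquinone. The chosen plan creates C2 directly at the chromene oxidation level.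

Alternative 3: Cut O1–C2 and close the ring by palladium-catalysed asymmetric allylic alkylation (Tsuji–Trost type). The phenol of allylic carbonate A5 would attack the π-allyl complex to give the 2-vinylchroman A6. This sets ring and stereocentre together, but at the chroman level. A benzylic dehydrogenation across C3–C4 of an electron-rich arene, in the presence of the vinyl group, would still be needed. A5 also requires a geometrically pure trisubstituted allylic carbonate built on the arene, because the olefin geometry decides the enantiomer, so the route is longer.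

Key step: step 7

Assumption: which antipode of the chiral molybdenum catalyst engages the pro-S vinyl group of 9 cannot be derived with certainty from a model; both antipodes are accessible and the route assumes the one that gives (S)-10.

## Route

Step 1
Reactants: 1 2-methylbenzene-1,4-diol (methylhydroquinone)
Product: 2 2-methyl-4-[(triisopropylsilyl)oxy]phenol
Conditions: TIPSCl (1.05 equiv), imidazole, DMF, 0 °C
Reagents that add atoms: triisopropylsilyl chloride, CC(C)[Si](Cl)(C(C)C)C(C)C
Why: Imidazole-promoted silyl ether formation with a bulky chlorosilane should occur at the 4-OH, whose ortho positions are unsubstituted, in preference to the 1-OH flanked by the methyl group; regioisomer and bis-silyl ether are removed by chromatography.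

Step 2
Reactants: 2 2-methyl-4-[(triisopropylsilyl)oxy]phenol
Product: 3 2-hydroxy-3-methyl-5-[(triisopropylsilyl)oxy]benzaldehyde
Conditions: MgCl2, Et3N, (CH2O)n, MeCN, reflux
Reagents that add atoms: paraformaldehyde (formaldehyde), C=O
Why: Magnesium-mediated ortho-formylation of phenols (Casnati–Skattebøl reaction): the magnesium phenoxide delivers formaldehyde to the only free ortho position and the hydroxymethyl intermediate is oxidised in situ by hydride transfer to a second formaldehyde; the aryl TIPS ether should tolerate these conditions.

Step 3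
Reactants: 3 2-hydroxy-3-methyl-5-[(triisopropylsilyl)oxy]benzaldehyde
Product: 4 2-ethenyl-6-methyl-4-[(triisopropylsilyl)oxy]phenol
Conditions: Ph3PCH3Br (2.5 equiv), KHMDS (2.4 equiv), THF, 0 °C → rt; NH4Cl work-up
Reagents that add atoms: methyltriphenylphosphonium bromide, C[P+](c1ccccc1)(c1ccccc1)c1ccccc1.[Br-]
Why: Wittig methylenation; the first equivalent of ylide is consumed by the phenol and the phenoxide aldehyde is then olefinated by the excess; 4 is used promptly because 2-vinylphenols oligomerise on storage.

Step 4
Reactants: 4 2-ethenyl-6-methyl-4-[(triisopropylsilyl)oxy]phenol; 5 diethyl 2-bromo-2-methylpropanedioate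
Product: 6 diethyl 2-{2-ethenyl-6-methyl-4-[(triisopropylsilyl)oxy]phenoxy}-2-methylpropanedioate
Conditions: K2CO3, DMF, 50 °C
Reagents that add atoms: none
Why: Williamson-type O-alkylation at a tertiary carbon that is activated by two ester groups; the product has no α-hydrogen, so no condensation can follow, and the future C2 enters as an achiral carbon with two identical arms.

Step 5
Reactants: 6 diethyl 2-{2-ethenyl-6-methyl-4-[(triisopropylsilyl)oxy]phenoxy}-2-methylpropanedioate
Product: 7 2-{2-ethenyl-6-methyl-4-[(triisopropylsilyl)oxy]phenoxy}-2-methylpropane-1,3-diol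
Conditions: LiAlH4, THF, 0 °C; aq NaOH work-up
Reagents that add atoms: none
Why: Hydride reduction of both esters to a stable prochiral 1,3-diol; styrene and aryl silyl ether are inert to LiAlH4 at 0 °C.

Step 6
Reactants: 7 2-{2-ethenyl-6-methyl-4-[(triisopropylsilyl)oxy]phenoxy}-2-methylpropane-1,3-diol
Product: 9 {3-ethenyl-5-methyl-4-[(3-methylpenta-1,4-dien-3-yl)oxy]phenoxy}tri(propan-2-yl)silane (achiral triene), via dialdehyde 8 (not isolated)
Conditions: (COCl)2, DMSO, CH2Cl2, −78 °C; Et3N, −78 → −30 °C; then Ph3P=CH2 (from Ph3PCH3Br, KHMDS, THF; excess), −78 °C → rt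
Reagents that add atoms: methyltriphenylphosphonium bromide, C[P+](c1ccccc1)(c1ccccc1)c1ccccc1.[Br-]
Why: One-pot Swern oxidation and Wittig methylenation, so that the non-enolisable but electrophilic 1,3-dialdehyde 8 is trapped as it forms; both arms react identically and the product is achiral and is kept away from acid (doubly allylic tertiary ether).

Step 7
Reactants: 9 {3-ethenyl-5-methyl-4-[(3-methylpenta-1,4-dien-3-yl)oxy]phenoxy}tri(propan-2-yl)silane
Product: 10 {[(2S)-2-ethenyl-2,8-dimethyl-2H-chromen-6-yl]oxy}tri(propan-2-yl)silane
Conditions: Mo(N-2,6-iPr2C6H3)(CHCMe2Ph)[3,3'-di-tert-butyl-5,5',6,6'-tetramethylbiphenyl-2,2'-diolate] (single antipode, 5 mol %), C6H6, 0.05 M, 22 °C, glovebox, N2 sweep, dark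
Reagents that add atoms: none
Why: Catalytic asymmetric ring-closing metathesis that desymmetrises an achiral triene; the closest known reaction type is the molybdenum-catalysed enantioselective RCM of prochiral trienes to five- and six-membered unsaturated cyclic ethers, tertiary ethers included, together with the metathetic formation of 2H-chromenes from styrenyl ethers. The catalyst should initiate at the unhindered styrenyl olefin, since the two C2 vinyl groups sit on a fully substituted carbon, giving an aryl-substituted Mo alkylidene and ethylene. Intramolecular [2+2] cycloaddition of this alkylidene with one of the two enantiotopic vinyl groups and cycloreversion close the six-membered pyran ring by forming C3=C4 (closure by metathesis, cis olefin enforced by the ring; the two C2 vinyls cannot close on each other because that would be a three-membered ring) and return Mo=CH2. C2, the only stereocentre, is set by catalyst control: in the two diastereomeric metallacyclobutane transition states the methyl group and the spectator vinyl group exchange pseudo-axial and pseudo-equatorial sites on the forming ring, and the chiral biphenolate/imido pocket is relied on to tell the planar vinyl from the methyl group so that the pro-S vinyl reacts. The step needs group selectivity and kinetic control: the product olefin is a cis-disubstituted styrenyl bond next to a quaternary carbon and should reopen only slowly, and ethylene is swept away so that ring opening and re-closure do not erode the selectivity. No carbonyl or protic group is present and the C2–O1 bond is never broken, so the configuration once set cannot be lost in this step.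

Step 8
Reactants: 11 methyl 2-[bis(2,2,2-trifluoroethoxy)phosphoryl]acetate; 12 5-bromo-2-methylpent-2-ene
Product: 13 methyl 2-[bis(2,2,2-trifluoroethoxy)phosphoryl]-6-methylhept-5-enoate (racemic)
Conditions: NaH, THF/DMF, 0 °C; then 12, NaI (cat.), 50 °C
Reagents that add atoms: none
Why: C-alkylation of the sodium phosphonoacetate, as in the preparation of α-alkyl Still–Gennari reagents; the soft stabilised anion should favour SN2 on the primary homoallylic halide over elimination, and the configuration of the new α-carbon is irrelevant.

Step 9
Reactants: 14 pent-4-yn-1-ol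
Product: 16 (4E)-5-iodo-4-methylpent-4-en-1-ol, via alkenylalane 15 (not isolated)
Conditions: AlMe3 (3 equiv), Cp2ZrCl2 (0.25 equiv), CH2Cl2, 0 °C → rt; then I2, THF, −30 → 0 °C; aq K2CO3
Reagents that add atoms: trimethylaluminium, C[Al](C)C; iodine, II
Why: Negishi zirconium-catalysed carboalumination: syn addition of Me–Al across the terminal alkyne with aluminium at the terminus, then iodinolysis with retention, which fixes the E geometry of the future C3'=C4' bond.

Step 10
Reactants: 16 (4E)-5-iodo-4-methylpent-4-en-1-ol
Product: 17 (4E)-5-iodo-4-methylpent-4-enal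
Conditions: Dess–Martin periodinane, NaHCO3, CH2Cl2, 0 °C → rt
Reagents that add atoms: none
Why: Buffered Dess–Martin oxidation of a primary alcohol to the aldehyde; the alkenyl iodide is not affected and the volatile aldehyde is used directly.

Step 11
Reactants: 17 (4E)-5-iodo-4-methylpent-4-enal; 13 methyl 2-[bis(2,2,2-trifluoroethoxy)phosphoryl]-6-methylhept-5-enoate
Product: 18 methyl (2Z,6E)-7-iodo-6-methyl-2-(4-methylpent-3-en-1-yl)hepta-2,6-dienoate
Conditions: 13, KHMDS, 18-crown-6, THF, −78 °C; then 17, −78 °C
Reagents that add atoms: none
Why: Still–Gennari variant of the Horner–Wadsworth–Emmons reaction: with the bis(trifluoroethyl) phosphonate and a dissociated potassium ion, fast irreversible elimination from the kinetic adduct should give the Z enoate (ester cis to the new chain), the geometry required at C7'=C8'; α-alkyl reagents of this type keep that preference with unbranched aliphatic aldehydes.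

Step 12
Reactants: 10 {[(2S)-2-ethenyl-2,8-dimethyl-2H-chromen-6-yl]oxy}tri(propan-2-yl)silane; 18 methyl (2Z,6E)-7-iodo-6-methyl-2-(4-methylpent-3-en-1-yl)hepta-2,6-dienoate
Product: 20 methyl (2Z,6E)-9-{(2S)-2,8-dimethyl-6-[(triisopropylsilyl)oxy]-2H-chromen-2-yl}-6-methyl-2-(4-methylpent-3-en-1-yl)nona-2,6-dienoate, via alkylborane 19 (not isolated)
Conditions: 9-BBN (1.3 equiv), THF, 0 °C → rt, dark; then 3 M aq K3PO4, 18, Pd(dppf)Cl2·CH2Cl2 (5 mol %), AsPh3 (10 mol %), DMF, rt
Reagents that add atoms: none
Why: Anti-Markovnikov hydroboration of the monosubstituted vinyl group by 9-BBN (much faster than addition to the cis-disubstituted ring olefin), then B-alkyl Suzuki–Miyaura coupling with retention of the E geometry of the alkenyl iodide, forms C2'–C3'; enoate, silyl ether and the C2 stereocentre are not involved.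

Step 13
Reactants: 20 methyl (2Z,6E)-9-{(2S)-2,8-dimethyl-6-[(triisopropylsilyl)oxy]-2H-chromen-2-yl}-6-methyl-2-(4-methylpent-3-en-1-yl)nona-2,6-dienoate
Product: 22 (S)-sargachromenol, (2Z,6E)-9-[(2S)-6-hydroxy-2,8-dimethyl-2H-chromen-2-yl]-6-methyl-2-(4-methylpent-3-en-1-yl)nona-2,6-dienoic acid, via phenol ester 21 (not isolated)
Conditions: TBAF (1.1 equiv), THF, 0 °C, Ar, degassed; then LiOH·H2O (10 equiv), MeOH/H2O, 40 °C, dark; 1 M HCl to pH 4 at 0 °C
Reagents that add atoms: lithium hydroxide, [Li+].[OH-]
Why: Fluoride cleaves the aryl silyl ether and hydroxide then saponifies the hindered methyl ester (BAc2) in the same flask; the quaternary C2 cannot epimerise, and exclusion of air and light with a mildly acidic work-up protects the 6-hydroxychromene and the Z-enoate.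

## Compound list

1 | 2-methylbenzene-1,4-diol (methylhydroquinone) | Cc1cc(O)ccc1O | starting material
2 | 2-methyl-4-[(triisopropylsilyl)oxy]phenol | Cc1cc(O[Si](C(C)C)(C(C)C)C(C)C)ccc1O | intermediate
3 | 2-hydroxy-3-methyl-5-[(triisopropylsilyl)oxy]benzaldehyde | Cc1cc(O[Si](C(C)C)(C(C)C)C(C)C)cc(C=O)c1O | intermediate
4 | 2-ethenyl-6-methyl-4-[(triisopropylsilyl)oxy]phenol | Cc1cc(O[Si](C(C)C)(C(C)C)C(C)C)cc(C=C)c1O | intermediate
5 | diethyl 2-bromo-2-methylpropanedioate | CCOC(=O)C(C)(Br)C(=O)OCC | starting material
6 | diethyl 2-{2-ethenyl-6-methyl-4-[(triisopropylsilyl)oxy]phenoxy}-2-methylpropanedioate | CCOC(=O)C(C)(Oc1c(C)cc(O[Si](C(C)C)(C(C)C)C(C)C)cc1C=C)C(=O)OCC | intermediate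
7 | 2-{2-ethenyl-6-methyl-4-[(triisopropylsilyl)oxy]phenoxy}-2-methylpropane-1,3-diol | OCC(C)(CO)Oc1c(C)cc(O[Si](C(C)C)(C(C)C)C(C)C)cc1C=C | intermediate
8 | 2-{2-ethenyl-6-methyl-4-[(triisopropylsilyl)oxy]phenoxy}-2-methylpropanedial | O=CC(C)(C=O)Oc1c(C)cc(O[Si](C(C)C)(C(C)C)C(C)C)cc1C=C | intermediate (not isolated)
9 | {3-ethenyl-5-methyl-4-[(3-methylpenta-1,4-dien-3-yl)oxy]phenoxy}tri(propan-2-yl)silane | C=CC(C)(C=C)Oc1c(C)cc(O[Si](C(C)C)(C(C)C)C(C)C)cc1C=C | intermediate
10 | {[(2S)-2-ethenyl-2,8-dimethyl-2H-chromen-6-yl]oxy}tri(propan-2-yl)silane | C=C[C@@]1(C)C=Cc2cc(O[Si](C(C)C)(C(C)C)C(C)C)cc(C)c2O1 | intermediate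
11 | methyl 2-[bis(2,2,2-trifluoroethoxy)phosphoryl]acetate | COC(=O)CP(=O)(OCC(F)(F)F)OCC(F)(F)F | starting material
12 | 5-bromo-2-methylpent-2-ene | CC(C)=CCCBr | starting material
13 | methyl 2-[bis(2,2,2-trifluoroethoxy)phosphoryl]-6-methylhept-5-enoate (racemic) | COC(=O)C(CCC=C(C)C)P(=O)(OCC(F)(F)F)OCC(F)(F)F | intermediate
14 | pent-4-yn-1-ol | C#CCCCO | starting material
15 | [(1E)-5-[(dimethylalumanyl)oxy]-2-methylpent-1-en-1-yl]dimethylalumane | C[Al](C)OCCC/C(C)=C/[Al](C)C | intermediate (not isolated)
16 | (4E)-5-iodo-4-methylpent-4-en-1-ol | OCCC/C(C)=C/I | intermediate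
17 | (4E)-5-iodo-4-methylpent-4-enal | O=CCC/C(C)=C/I | intermediate
18 | methyl (2Z,6E)-7-iodo-6-methyl-2-(4-methylpent-3-en-1-yl)hepta-2,6-dienoate | CC(C)=CCC/C(=C/CC/C(C)=C/I)C(=O)OC | intermediate
19 | 9-{2-[(2S)-2,8-dimethyl-6-[(triisopropylsilyl)oxy]-2H-chromen-2-yl]ethyl}-9-borabicyclo[3.3.1]nonane | C(C[C@@]1(C)C=Cc2cc(O[Si](C(C)C)(C(C)C)C(C)C)cc(C)c2O1)B1C2CCCC1CCC2 | intermediate (not isolated)
20 | methyl (2Z,6E)-9-{(2S)-2,8-dimethyl-6-[(triisopropylsilyl)oxy]-2H-chromen-2-yl}-6-methyl-2-(4-methylpent-3-en-1-yl)nona-2,6-dienoate | CC(C)=CCC/C(=C/CC/C(C)=C/CC[C@@]1(C)C=Cc2cc(O[Si](C(C)C)(C(C)C)C(C)C)cc(C)c2O1)C(=O)OC | intermediate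
21 | methyl (2Z,6E)-9-[(2S)-6-hydroxy-2,8-dimethyl-2H-chromen-2-yl]-6-methyl-2-(4-methylpent-3-en-1-yl)nona-2,6-dienoate | CC(C)=CCC/C(=C/CC/C(C)=C/CC[C@@]1(C)C=Cc2cc(O)cc(C)c2O1)C(=O)OC | intermediate (not isolated)
22 | (S)-sargachromenol, (2Z,6E)-9-[(2S)-6-hydroxy-2,8-dimethyl-2H-chromen-2-yl]-6-methyl-2-(4-methylpent-3-en-1-yl)nona-2,6-dienoic acid | CC(C)=CCC/C(=C/CC/C(C)=C/CC[C@@]1(C)C=Cc2cc(O)cc(C)c2O1)C(=O)O | target

## Step count and least certain steps

Total step count: 13. Longest linear sequence: 9 (steps 1–7, 12, 13); the chain fragment takes 4 steps (8–11) on two branches.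

Step 7 (key step). The likely failure is insufficient discrimination between the two enantiotopic vinyl groups, because the methyl and the spectator vinyl that must be told apart are close in size. A second failure is erosion of enantiomeric purity by ring opening and re-closure through the molybdenum methylidene if ethylene accumulates. The fallback sets the same prochiral carbon by an enzyme instead of a metathesis catalyst; it sets out from 7 and comes back at 10. Lipase-catalysed mono-acetylation of the prochiral diol 7 (vinyl acetate, MTBE; enzyme selected for this sense) would give (2R)-2-{2-ethenyl-6-methyl-4-[(triisopropylsilyl)oxy]phenoxy}-3-hydroxy-2-methylpropyl acetate F1. Dess–Martin oxidation of the free arm would give the aldehyde (2S)-2-{2-ethenyl-6-methyl-4-[(triisopropylsilyl)oxy]phenoxy}-2-methyl-3-oxopropyl acetate F2. Wittig methylenation would give (2R)-2-{2-ethenyl-6-methyl-4-[(triisopropylsilyl)oxy]phenoxy}-2-methylbut-3-en-1-yl acetate F3. Ring-closing metathesis with an achiral second-generation ruthenium benzylidene catalyst, for which no group selection is needed because only one C2 vinyl is present, would give {(2R)-2,8-dimethyl-6-[(triisopropylsilyl)oxy]-2H-chromen-2-yl}methyl acetate F4. Methanolysis (K2CO3, MeOH) would give {(2R)-2,8-dimethyl-6-[(triisopropylsilyl)oxy]-2H-chromen-2-yl}methanol F5. Dess–Martin oxidation would give (2R)-2,8-dimethyl-6-[(triisopropylsilyl)oxy]-2H-chromene-2-carbaldehyde F6, which cannot epimerise, and Wittig methylenation of F6 gives 10.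

Step 4. Substitution at the tertiary carbon of 5 by a 2,6-disubstituted phenoxide may be slow. Bromine transfer to the phenoxide (halophilic attack) or loss of HBr from 5 could then compete. The fallback builds the quaternary carbon by C-methylation instead of O-alkylation at a tertiary centre; it sets out from 4 and comes back at 6. The phenol 4 would be alkylated with the much more reactive secondary diethyl bromomalonate (K2CO3, acetone) to give diethyl 2-{2-ethenyl-6-methyl-4-[(triisopropylsilyl)oxy]phenoxy}propanedioate F7. Deprotonation (NaH, THF) and methylation with iodomethane would then give 6.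

Step 6. The 1,3-dialdehyde 8 may hydrate or undergo base-induced C–C fragmentation (deformylation) before both carbonyls are olefinated, or the second olefination may stall. The fallback separates carbon addition from elimination (Peterson olefination); it sets out from 7 and comes back at 9. After the Swern oxidation of 7, the cold solution of 8 would be treated with Me3SiCH2MgCl/CeCl3 at −78 °C. This fast, weakly basic addition would give 3-{2-ethenyl-6-methyl-4-[(triisopropylsilyl)oxy]phenoxy}-3-methyl-1,5-bis(trimethylsilyl)pentane-2,4-diol F8 as a mixture of diastereomers, which is of no consequence. Syn elimination with KH in THF would give 9 without exposing the acid-sensitive ether to acid.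

Step 12. Transmetallation of the alkylborane may be slow, leading to protodeboronation or β-hydride elimination. The aryl silyl ether may be partly lost in the basic aqueous medium, and Pd(0) might ionise the allylic C2–O1 bond. The fallback changes the nucleophile to an organozinc under anhydrous conditions (Negishi coupling); it sets out from 10 and comes back at 20. Hydroboration of 10 with 9-BBN and oxidation with NaBO3 would give 2-{(2S)-2,8-dimethyl-6-[(triisopropylsilyl)oxy]-2H-chromen-2-yl}ethan-1-ol F9. Appel iodination (I2, PPh3, imidazole) would give {[(2S)-2-(2-iodoethyl)-2,8-dimethyl-2H-chromen-6-yl]oxy}tri(propan-2-yl)silane F10. Zinc insertion (Zn dust, LiCl, THF) would give (2-{(2S)-2,8-dimethyl-6-[(triisopropylsilyl)oxy]-2H-chromen-2-yl}ethyl)zinc iodide F11. Palladium-catalysed coupling of F11 with 18 would give 20 with retention of the alkenyl geometry.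

## Further compounds

F1 | step 7 | (2R)-2-{2-ethenyl-6-methyl-4-[(triisopropylsilyl)oxy]phenoxy}-3-hydroxy-2-methylpropyl acetate | CC(=O)OC[C@@](Oc1c(C)cc(O[Si](C(C)C)(C(C)C)C(C)C)cc1C=C)(C)CO
F2 | step 7 | (2S)-2-{2-ethenyl-6-methyl-4-[(triisopropylsilyl)oxy]phenoxy}-2-methyl-3-oxopropyl acetate | CC(=O)OC[C@@](Oc1c(C)cc(O[Si](C(C)C)(C(C)C)C(C)C)cc1C=C)(C)C=O
F3 | step 7 | (2R)-2-{2-ethenyl-6-methyl-4-[(triisopropylsilyl)oxy]phenoxy}-2-methylbut-3-en-1-yl acetate | CC(=O)OC[C@@](Oc1c(C)cc(O[Si](C(C)C)(C(C)C)C(C)C)cc1C=C)(C)C=C
F4 | step 7 | {(2R)-2,8-dimethyl-6-[(triisopropylsilyl)oxy]-2H-chromen-2-yl}methyl acetate | CC(=O)OC[C@@]1(C)C=Cc2cc(O[Si](C(C)C)(C(C)C)C(C)C)cc(C)c2O1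
F5 | step 7 | {(2R)-2,8-dimethyl-6-[(triisopropylsilyl)oxy]-2H-chromen-2-yl}methanol | OC[C@@]1(C)C=Cc2cc(O[Si](C(C)C)(C(C)C)C(C)C)cc(C)c2O1
F6 | step 7 | (2R)-2,8-dimethyl-6-[(triisopropylsilyl)oxy]-2H-chromene-2-carbaldehyde | O=C[C@@]1(C)C=Cc2cc(O[Si](C(C)C)(C(C)C)C(C)C)cc(C)c2O1
F7 | step 4 | diethyl 2-{2-ethenyl-6-methyl-4-[(triisopropylsilyl)oxy]phenoxy}propanedioate | CCOC(=O)C(Oc1c(C)cc(O[Si](C(C)C)(C(C)C)C(C)C)cc1C=C)C(=O)OCC
F8 | step 6 | 3-{2-ethenyl-6-methyl-4-[(triisopropylsilyl)oxy]phenoxy}-3-methyl-1,5-bis(trimethylsilyl)pentane-2,4-diol | C[Si](C)(C)CC(O)C(C)(Oc1c(C)cc(O[Si](C(C)C)(C(C)C)C(C)C)cc1C=C)C(O)C[Si](C)(C)C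
F9 | step 12 | 2-{(2S)-2,8-dimethyl-6-[(triisopropylsilyl)oxy]-2H-chromen-2-yl}ethan-1-ol | OCC[C@@]1(C)C=Cc2cc(O[Si](C(C)C)(C(C)C)C(C)C)cc(C)c2O1
F10 | step 12 | {[(2S)-2-(2-iodoethyl)-2,8-dimethyl-2H-chromen-6-yl]oxy}tri(propan-2-yl)silane | ICC[C@@]1(C)C=Cc2cc(O[Si](C(C)C)(C(C)C)C(C)C)cc(C)c2O1
F11 | step 12 | (2-{(2S)-2,8-dimethyl-6-[(triisopropylsilyl)oxy]-2H-chromen-2-yl}ethyl)zinc iodide | I[Zn]CC[C@@]1(C)C=Cc2cc(O[Si](C(C)C)(C(C)C)C(C)C)cc(C)c2O1
A1 | alternative 1 | methyl (2Z,6E,10E)-6,10-dimethyl-2-(4-methylpent-3-en-1-yl)-12-oxododeca-2,6,10-trienoate | CC(C)=CCC/C(=C/CC/C(C)=C/CC/C(C)=C/C=O)C(=O)OC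
A2 | alternative 1 | methyl (2Z,6E)-9-(6-hydroxy-2,8-dimethyl-2H-chromen-2-yl)-6-methyl-2-(4-methylpent-3-en-1-yl)nona-2,6-dienoate (racemic at C2) | CC(C)=CCC/C(=C/CC/C(C)=C/CCC1(C)C=Cc2cc(O)cc(C)c2O1)C(=O)OC
A3 | alternative 2 | 2,8-dimethyl-6-[(triisopropylsilyl)oxy]-4H-chromen-4-one | Cc1cc(=O)c2cc(O[Si](C(C)C)(C(C)C)C(C)C)cc(C)c2o1
A4 | alternative 2 | (2R)-2,8-dimethyl-6-[(triisopropylsilyl)oxy]-2-[(trimethylsilyl)ethynyl]-2,3-dihydro-4H-chromen-4-one | C[Si](C)(C)C#C[C@@]1(C)CC(=O)c2cc(O[Si](C(C)C)(C(C)C)C(C)C)cc(C)c2O1
A5 | alternative 3 | (2E)-5-{2-hydroxy-3-methyl-5-[(triisopropylsilyl)oxy]phenyl}-3-methylpent-2-en-1-yl methyl carbonate | COC(=O)OC/C=C(\C)CCc1cc(O[Si](C(C)C)(C(C)C)C(C)C)cc(C)c1O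
A6 | alternative 3 | {[(2R)-2-ethenyl-2,8-dimethyl-3,4-dihydro-2H-chromen-6-yl]oxy}tri(propan-2-yl)silane | C=C[C@@]1(C)CCc2cc(O[Si](C(C)C)(C(C)C)C(C)C)cc(C)c2O1
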